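**Retrosynthetic overview**

1. The C5 methyl ether comes from O-methylation of a tertiary o-quinol, and the C5–allyl bond from carbonyl allylation (allylboration) of the C5 ketone of a 5,6-dione, itself made by ortho-oxidation of a 6-phenol.
2. The dihydrofuran ring is closed at O1–C2 by acid-mediated capture of a veratryl-stabilised benzylic cation by the ortho-phenol, giving the 2,3-trans ring.
3. The key C2–C3 bond is made by an intermolecular Evans syn-aldol of an N-(arylacetyl)oxazolidinone with veratraldehyde (sets C3); the acyl carbon is then reduced to the C3 methyl.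
4. The arylacetic acid comes from 2,4-dihydroxyacetophenone (benzylation, Willgerodt–Kindler, hydrolysis).
5. Ring order: resorcinol-derived benzene ring (bought) → dihydrofuran ring (step 11) → dearomatisation of the benzene ring to the cyclohexa-2,4-dienone (steps 12–14).

Assumption (benzofuran numbering throughout): the remote C2/C3 centres give no useful facial bias at C5, so the (5S)-epimer is secured in step 13 by chromatographic separation of the two C5 diastereomers.

**Route**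

Step 1
Reactants: 1 1-(2,4-dihydroxyphenyl)ethan-1-one
Product: 2 1-[2,4-bis(benzyloxy)phenyl]ethan-1-one
Conditions: BnBr (2.4 eq), K2CO3, KI (cat.), DMF, 80 °C
Reagents that add atoms: benzyl bromide, BrCc1ccccc1
Why: Williamson etherification of both phenols (heat and iodide overcome the H-bonded 2-OH) installs benzyl ethers that survive the later base, boron, hydride and sulfonylation steps and are removed by hydrogenolysis.

Step 2
Reactants: 2 1-[2,4-bis(benzyloxy)phenyl]ethan-1-one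
Product: 3 2-[2,4-bis(benzyloxy)phenyl]-1-(morpholin-4-yl)ethane-1-thione
Conditions: S8, morpholine, 130 °C
Reagents that add atoms: sulfur, S1SSSSSSS1; morpholine, C1COCCN1
Why: The Willgerodt–Kindler reaction moves the oxidised carbon of the aryl methyl ketone to the chain terminus as a thioamide, giving the arylacetic acid oxidation level with the aryl benzyl ethers untouched.

Step 3
Reactants: 3 2-[2,4-bis(benzyloxy)phenyl]-1-(morpholin-4-yl)ethane-1-thione
Product: 4 [2,4-bis(benzyloxy)phenyl]acetic acid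
Conditions: KOH, EtOH–H2O, reflux; then aq. HCl
Reagents that add atoms: water, O
Why: Alkaline hydrolysis of the thioamide gives the carboxylate (acid on work-up), and benzyl aryl ethers are inert to hot aqueous base.

Step 4
Reactants: 4 [2,4-bis(benzyloxy)phenyl]acetic acid; 5 (4R)-4-benzyl-1,3-oxazolidin-2-one
Product: 7 (4R)-4-benzyl-3-{[2,4-bis(benzyloxy)phenyl]acetyl}-1,3-oxazolidin-2-one, via mixed pivalic anhydride 6 (not isolated)
Conditions: PivCl, Et3N, THF, −20 °C; then 5, LiCl, −20 °C → rt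
Reagents that add atoms: none
Why: N-Acylation of the Evans auxiliary through the mixed anhydride occurs at the less hindered arylacetyl carbonyl and touches no stereocentre.

Step 5
Reactants: 7 (4R)-4-benzyl-3-{[2,4-bis(benzyloxy)phenyl]acetyl}-1,3-oxazolidin-2-one; 8 3,4-dimethoxybenzaldehyde
Product: 11 (4R)-4-benzyl-3-[(2R,3R)-2-[2,4-bis(benzyloxy)phenyl]-3-(3,4-dimethoxyphenyl)-3-hydroxypropanoyl]-1,3-oxazolidin-2-one, via boron Z-enolate 9 (not isolated), via boron aldolate 10 (not isolated)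
Conditions: Bu2BOTf, iPr2NEt, CH2Cl2, −78 → 0 °C; 8, −78 → 0 °C; pH 7 buffer, MeOH, 30% H2O2, 0 °C
Reagents that add atoms: none
Why: In this Evans syn-aldol reaction the (Z)-boron enolate adds to the aldehyde through a closed Zimmerman–Traxler chair on the face away from the auxiliary benzyl group, forming the C2–C3 bond and setting the future C3 as R (kept to the target) together with the syn carbinol centre.

Step 6
Reactants: 11 (4R)-4-benzyl-3-[(2R,3R)-2-[2,4-bis(benzyloxy)phenyl]-3-(3,4-dimethoxyphenyl)-3-hydroxypropanoyl]-1,3-oxazolidin-2-one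
Product: 12 (4R)-4-benzyl-3-[(2R,3R)-2-[2,4-bis(benzyloxy)phenyl]-3-[(tert-butyldimethylsilyl)oxy]-3-(3,4-dimethoxyphenyl)propanoyl]-1,3-oxazolidin-2-one
Conditions: TBSOTf, 2,6-lutidine, CH2Cl2, 0 °C
Reagents that add atoms: tert-butyldimethylsilyl trifluoromethanesulfonate, CC(C)(C)[Si](C)(C)OS(=O)(=O)C(F)(F)F
Why: Silylation of the secondary benzylic alcohol blocks retro-aldol cleavage and alkoxide side reactions in the following hydride steps.

Step 7
Reactants: 12 (4R)-4-benzyl-3-[(2R,3R)-2-[2,4-bis(benzyloxy)phenyl]-3-[(tert-butyldimethylsilyl)oxy]-3-(3,4-dimethoxyphenyl)propanoyl]-1,3-oxazolidin-2-one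
Product: 13 (2S,3R)-2-[2,4-bis(benzyloxy)phenyl]-3-[(tert-butyldimethylsilyl)oxy]-3-(3,4-dimethoxyphenyl)propan-1-ol
Conditions: LiBH4, THF, 0 °C → rt
Reagents that add atoms: none
Why: Reductive cleavage of the exocyclic imide carbonyl gives the primary alcohol and releases the auxiliary without enolisation, so the α-centre is unchanged (the descriptor changes only through CIP priorities).

Step 8
Reactants: 13 (2S,3R)-2-[2,4-bis(benzyloxy)phenyl]-3-[(tert-butyldimethylsilyl)oxy]-3-(3,4-dimethoxyphenyl)propan-1-ol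
Product: 14 (2S,3R)-2-[2,4-bis(benzyloxy)phenyl]-3-[(tert-butyldimethylsilyl)oxy]-3-(3,4-dimethoxyphenyl)propyl 4-methylbenzenesulfonate
Conditions: TsCl, Et3N, DMAP (cat.), CH2Cl2, 0 °C → rt
Reagents that add atoms: 4-methylbenzenesulfonyl chloride, Cc1ccc(cc1)S(Cl)(=O)=O
Why: Sulfonylation of the unhindered primary alcohol provides the leaving group for deoxygenation while the silyl and benzyl ethers are inert.

Step 9
Reactants: 14 (2S,3R)-2-[2,4-bis(benzyloxy)phenyl]-3-[(tert-butyldimethylsilyl)oxy]-3-(3,4-dimethoxyphenyl)propyl 4-methylbenzenesulfonate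
Product: 15 {[(1R,2R)-2-[2,4-bis(benzyloxy)phenyl]-1-(3,4-dimethoxyphenyl)propyl]oxy}(tert-butyl)dimethylsilane
Conditions: LiEt3BH, THF, 0 °C → rt
Reagents that add atoms: none
Why: SN2 displacement of the primary tosylate by Super-Hydride converts the former acyl carbon into the C3 methyl group without touching either stereocentre or the ether protecting groups.

Step 10
Reactants: 15 {[(1R,2R)-2-[2,4-bis(benzyloxy)phenyl]-1-(3,4-dimethoxyphenyl)propyl]oxy}(tert-butyl)dimethylsilane
Product: 16 4-[(1R,2R)-1-[(tert-butyldimethylsilyl)oxy]-1-(3,4-dimethoxyphenyl)propan-2-yl]benzene-1,3-diol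
Conditions: H2 (1 atm), 10% Pd/C, EtOAc, rt
Reagents that add atoms: none
Why: Neutral hydrogenolysis removes both O-benzyl groups, while the silyl-protected benzylic C–O bond and the aryl methyl ethers are stable under these conditions.

Step 11
Reactants: 16 4-[(1R,2R)-1-[(tert-butyldimethylsilyl)oxy]-1-(3,4-dimethoxyphenyl)propan-2-yl]benzene-1,3-diol
Product: 18 (2R,3R)-2-(3,4-dimethoxyphenyl)-3-methyl-2,3-dihydro-1-benzofuran-6-ol, via benzylic cation 17 (not isolated)
Conditions: CF3CO2H (5 eq), CH2Cl2 (0.02 M), 0 °C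
Reagents that add atoms: none
Why: Acid ionises the electron-rich benzylic silyl ether to a 3,4-dimethoxybenzyl cation that the ortho-phenol captures in an SN1 cycloetherification, setting C2 as R trans to the C3 methyl because the cis ether re-ionises and equilibrates to the more stable trans ring.

Step 12
Reactants: 18 (2R,3R)-2-(3,4-dimethoxyphenyl)-3-methyl-2,3-dihydro-1-benzofuran-6-ol
Product: 19 (2R,3R)-2-(3,4-dimethoxyphenyl)-3-methyl-2,3-dihydro-1-benzofuran-5,6-dione
Conditions: IBX (1.1 eq), DMF, rt, dark; neutral work-up, used at once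
Reagents that add atoms: 2-iodoxybenzoic acid, O=C1OI(=O)(O)c2ccccc12
Why: IBX-mediated ortho-oxygenation of the phenol takes place at the less hindered ortho carbon C5 (para to the ring oxygen) and gives the 4-alkoxy-o-quinone, whose C6 carbonyl is a stabilised vinylogous ester; the aryl methyl ethers and the benzylic ether are inert at rt.

Step 13
Reactants: 19 (2R,3R)-2-(3,4-dimethoxyphenyl)-3-methyl-2,3-dihydro-1-benzofuran-5,6-dione; 20 2-allyl-4,4,5,5-tetramethyl-1,3,2-dioxaborolane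
Product: 22 (2R,3R,5S)-5-allyl-2-(3,4-dimethoxyphenyl)-5-hydroxy-3-methyl-2,3-dihydro-1-benzofuran-6(5H)-one, via pinacolboryl ether 21 (not isolated)
Conditions: 20 (1.5 eq), CH2Cl2, −20 → 0 °C; aq. NaHCO3; chromatography
Reagents that add atoms: none
Why: Uncatalysed carbonyl allylboration through a six-membered chair adds the allyl group to the more electrophilic C5 ketone (C6=O is a deactivated vinylogous ester), creating C5 without bias from the remote C2/C3 centres, so the (5S)-epimer 22 is separated from its (5R)-diastereomer on silica.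

Step 14
Reactants: 22 (2R,3R,5S)-5-allyl-2-(3,4-dimethoxyphenyl)-5-hydroxy-3-methyl-2,3-dihydro-1-benzofuran-6(5H)-one
Product: 23 (2R,3R,5S)-5-allyl-2-(3,4-dimethoxyphenyl)-5-methoxy-3-methyl-2,3-dihydro-1-benzofuran-6(5H)-one
Conditions: NaH, MeI, DMF, 0 °C
Reagents that add atoms: iodomethane, CI
Why: Williamson O-methylation of the tertiary α-ketol alkoxide gives the methyl ether, and since C5 is quaternary and the C3–H is not conjugated to the C6 carbonyl, none of the three stereocentres can epimerise.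

**Compound list**

1 | 1-(2,4-dihydroxyphenyl)ethan-1-one | CC(=O)c1ccc(O)cc1O | starting material
2 | 1-[2,4-bis(benzyloxy)phenyl]ethan-1-one | CC(=O)c1ccc(OCc2ccccc2)cc1OCc1ccccc1 | intermediate
3 | 2-[2,4-bis(benzyloxy)phenyl]-1-(morpholin-4-yl)ethane-1-thione | S=C(Cc1ccc(OCc2ccccc2)cc1OCc1ccccc1)N1CCOCC1 | intermediate
4 | [2,4-bis(benzyloxy)phenyl]acetic acid | OC(=O)Cc1ccc(OCc2ccccc2)cc1OCc1ccccc1 | intermediate
5 | (4R)-4-benzyl-1,3-oxazolidin-2-one | O=C1N[C@H](Cc2ccccc2)CO1 | starting material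
6 | [2,4-bis(benzyloxy)phenyl]acetic pivalic anhydride | CC(C)(C)C(=O)OC(=O)Cc1ccc(OCc2ccccc2)cc1OCc1ccccc1 | intermediate
7 | (4R)-4-benzyl-3-{[2,4-bis(benzyloxy)phenyl]acetyl}-1,3-oxazolidin-2-one | O=C(Cc1ccc(OCc2ccccc2)cc1OCc1ccccc1)N1[C@H](Cc2ccccc2)COC1=O | intermediate
8 | 3,4-dimethoxybenzaldehyde (veratraldehyde) | O=Cc1ccc(OC)c(OC)c1 | starting material
9 | (Z)-O-dibutylboryl enolate of 7 | CCCCB(CCCC)O/C(=C\c1ccc(OCc2ccccc2)cc1OCc1ccccc1)N1[C@H](Cc2ccccc2)COC1=O | intermediate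
10 | O-dibutylboryl aldolate of 11 | CCCCB(CCCC)O[C@@H](c1ccc(OC)c(OC)c1)[C@@H](c1ccc(OCc2ccccc2)cc1OCc1ccccc1)C(=O)N1[C@H](Cc2ccccc2)COC1=O | intermediate
11 | (4R)-4-benzyl-3-[(2R,3R)-2-[2,4-bis(benzyloxy)phenyl]-3-(3,4-dimethoxyphenyl)-3-hydroxypropanoyl]-1,3-oxazolidin-2-one | O[C@@H](c1ccc(OC)c(OC)c1)[C@@H](c1ccc(OCc2ccccc2)cc1OCc1ccccc1)C(=O)N1[C@H](Cc2ccccc2)COC1=O | intermediate
12 | (4R)-4-benzyl-3-[(2R,3R)-2-[2,4-bis(benzyloxy)phenyl]-3-[(tert-butyldimethylsilyl)oxy]-3-(3,4-dimethoxyphenyl)propanoyl]-1,3-oxazolidin-2-one | CC(C)(C)[Si](C)(C)O[C@@H](c1ccc(OC)c(OC)c1)[C@@H](c1ccc(OCc2ccccc2)cc1OCc1ccccc1)C(=O)N1[C@H](Cc2ccccc2)COC1=O | intermediate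
13 | (2S,3R)-2-[2,4-bis(benzyloxy)phenyl]-3-[(tert-butyldimethylsilyl)oxy]-3-(3,4-dimethoxyphenyl)propan-1-ol | CC(C)(C)[Si](C)(C)O[C@@H](c1ccc(OC)c(OC)c1)[C@@H](c1ccc(OCc2ccccc2)cc1OCc1ccccc1)CO | intermediate
14 | (2S,3R)-2-[2,4-bis(benzyloxy)phenyl]-3-[(tert-butyldimethylsilyl)oxy]-3-(3,4-dimethoxyphenyl)propyl 4-methylbenzenesulfonate | CC(C)(C)[Si](C)(C)O[C@@H](c1ccc(OC)c(OC)c1)[C@@H](c1ccc(OCc2ccccc2)cc1OCc1ccccc1)COS(=O)(=O)c1ccc(C)cc1 | intermediate
15 | {[(1R,2R)-2-[2,4-bis(benzyloxy)phenyl]-1-(3,4-dimethoxyphenyl)propyl]oxy}(tert-butyl)dimethylsilane | CC(C)(C)[Si](C)(C)O[C@@H](c1ccc(OC)c(OC)c1)[C@@H](c1ccc(OCc2ccccc2)cc1OCc1ccccc1)C | intermediate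
16 | 4-[(1R,2R)-1-[(tert-butyldimethylsilyl)oxy]-1-(3,4-dimethoxyphenyl)propan-2-yl]benzene-1,3-diol | CC(C)(C)[Si](C)(C)O[C@@H](c1ccc(OC)c(OC)c1)[C@@H](c1ccc(O)cc1O)C | intermediate
17 | 2-(2,4-dihydroxyphenyl)-1-(3,4-dimethoxyphenyl)propan-1-ylium (benzylic cation from 16, C-2 arrangement unchanged) | [CH+](c1ccc(OC)c(OC)c1)[C@@H](c1ccc(O)cc1O)C | intermediate
18 | (2R,3R)-2-(3,4-dimethoxyphenyl)-3-methyl-2,3-dihydro-1-benzofuran-6-ol | Oc1ccc2c(c1)O[C@@H](c1ccc(OC)c(OC)c1)[C@@H]2C | intermediate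
19 | (2R,3R)-2-(3,4-dimethoxyphenyl)-3-methyl-2,3-dihydro-1-benzofuran-5,6-dione | O=C1C=C2C(=CC1=O)O[C@@H](c1ccc(OC)c(OC)c1)[C@@H]2C | intermediate
20 | 2-allyl-4,4,5,5-tetramethyl-1,3,2-dioxaborolane (allylboronic acid pinacol ester) | C=CCB1OC(C)(C)C(C)(C)O1 | starting material
21 | O-pinacolboryl ether of 22 | C=CC[C@]1(OB2OC(C)(C)C(C)(C)O2)C=C2C(=CC1=O)O[C@@H](c1ccc(OC)c(OC)c1)[C@@H]2C | intermediate
22 | (2R,3R,5S)-5-allyl-2-(3,4-dimethoxyphenyl)-5-hydroxy-3-methyl-2,3-dihydro-1-benzofuran-6(5H)-one | C=CC[C@]1(O)C=C2C(=CC1=O)O[C@@H](c1ccc(OC)c(OC)c1)[C@@H]2C | intermediate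
23 | (2R,3R,5S)-5-allyl-2-(3,4-dimethoxyphenyl)-5-methoxy-3-methyl-2,3-dihydro-1-benzofuran-6(5H)-one | C=CC[C@]1(OC)C=C2C(=CC1=O)O[C@@H](c1ccc(OC)c(OC)c1)[C@@H]2C | target

**Totals and risks**

Total step count: 14. Longest linear sequence: 14 steps (1 → 23).

Step 12, the IBX oxidation, is risky because oxygenation could occur at C7, or the o-quinone could tautomerise through its C3–H towards the aromatic benzofuran catechol. The fallback sets out from 18 and introduces the C5 oxygen stepwise. Magnesium-mediated ortho-formylation (MgCl2, Et3N, paraformaldehyde, MeCN, reflux) gives (2R,3R)-2-(3,4-dimethoxyphenyl)-6-hydroxy-3-methyl-2,3-dihydro-1-benzofuran-5-carbaldehyde F1. Dakin oxidation (H2O2, aq. NaOH, 0 °C) gives the catechol (2R,3R)-2-(3,4-dimethoxyphenyl)-3-methyl-2,3-dihydro-1-benzofuran-5,6-diol F2. Neutral dehydrogenation with Ag2O (Et2O, Na2SO4, 0 °C, filter and use at once) comes back to the route at 19.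

Step 13, the allylboration, is risky because the quinone may be reduced, may react at C6, or may react too slowly; it is also the step where half the material is lost as the C5 epimer. The fallback sets out from 18 and reverses the polarity. NBS (1.0 eq, MeCN, −20 °C) gives (2R,3R)-5-bromo-2-(3,4-dimethoxyphenyl)-3-methyl-2,3-dihydro-1-benzofuran-6-ol F3. Stille coupling with allyltributylstannane (Pd(PPh3)4, DMF, 90 °C) gives (2R,3R)-5-allyl-2-(3,4-dimethoxyphenyl)-3-methyl-2,3-dihydro-1-benzofuran-6-ol F4. Hydroxylative phenol dearomatisation with stabilised IBX (SIBX, THF, rt) delivers the oxygen to the allyl-bearing ortho carbon and comes back to the route at 22, again after separation of the C5 epimers.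

Step 14, the methylation, is risky because the hindered tertiary α-ketol may resist alkylation or degrade under base. The fallback sets out from 19 and brings in the ether oxygen before the C–C bond. Ketalisation of the reactive C5 carbonyl (HC(OMe)3, MeOH, cat. CSA, 0 °C) gives (2R,3R)-2-(3,4-dimethoxyphenyl)-5,5-dimethoxy-3-methyl-2,3-dihydro-1-benzofuran-6(5H)-one F5. Hosomi–Sakurai substitution of one methoxy group through the oxocarbenium ion (allyltrimethylsilane, TMSOTf, CH2Cl2, −78 °C) comes back to the route at 23 after separation of the C5 epimer.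

**Further compounds**

F1 | step 12 | (2R,3R)-2-(3,4-dimethoxyphenyl)-6-hydroxy-3-methyl-2,3-dihydro-1-benzofuran-5-carbaldehyde | O=Cc1cc2c(cc1O)O[C@@H](c1ccc(OC)c(OC)c1)[C@@H]2C
F2 | step 12 | (2R,3R)-2-(3,4-dimethoxyphenyl)-3-methyl-2,3-dihydro-1-benzofuran-5,6-diol | Oc1cc2c(cc1O)O[C@@H](c1ccc(OC)c(OC)c1)[C@@H]2C
F3 | step 13 | (2R,3R)-5-bromo-2-(3,4-dimethoxyphenyl)-3-methyl-2,3-dihydro-1-benzofuran-6-ol | Brc1cc2c(cc1O)O[C@@H](c1ccc(OC)c(OC)c1)[C@@H]2C
F4 | step 13 | (2R,3R)-5-allyl-2-(3,4-dimethoxyphenyl)-3-methyl-2,3-dihydro-1-benzofuran-6-ol | C=CCc1cc2c(cc1O)O[C@@H](c1ccc(OC)c(OC)c1)[C@@H]2C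
F5 | step 14 | (2R,3R)-2-(3,4-dimethoxyphenyl)-5,5-dimethoxy-3-methyl-2,3-dihydro-1-benzofuran-6(5H)-one | COC1(OC)C=C2C(=CC1=O)O[C@@H](c1ccc(OC)c(OC)c1)[C@@H]2C
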